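On Friday's flask L keeps a leftover, for its half-life on the way to D alone, 28 s, is longer than the run of 20 s; D.Q needs Q as well, so the reckoning follows Q.

all flasks: L 20 mM; J 3.0 mM (held); time 20 s
- Thursday's: temperature 125 °C
- Friday's: temperature 110 °C

    L + D.Q → L.D.Q (k1 = 0.49 L mol⁻¹ s⁻¹, Ea1 = 77.0 kJ mol⁻¹)
    J ⇌ Z, rate k2*(csat - [Z]) (k2 = 0.18 s⁻¹, csat = 3.0 mM)
    D + Q → D.Q (k3 = 14 L mol⁻¹ s⁻¹, Ea3 = 63.0 kJ mol⁻¹)
    E ⇌ D.Q, rate k4*(cs4 - [D.Q]) while solid is left; crystals form when [D.Q] > cs4 (cs4 = 7.0 mM, k4 = 1.5 s⁻¹)
    Z → Q (k5 = 0.11 s⁻¹, Ea5 = 89.0 kJ mol⁻¹)
    L → D (k6 = 0.025 s⁻¹, Ea6 = 93.0 kJ mol⁻¹)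
    (constants at 110 °C)

* which of the two there is more of at the end, counted by the L in each, Thursday's (L.D.Q / D.Q)
* which of the two there is more of at the end, counted by the L in each, Friday's (L.D.Q / D.Q)
* how much D.Q is there at the end, in percent of the L charged: Thursday's
* how much D.Q is there at the end, in percent of the L charged: Friday's

- percentages count the L that a species holds: one L.D.Q counts as two
- D.Q is meant together with its E
- solid, in amounts per volume of the solution: E
- at the start none of Z is dissolved
- the constants hold at 110 °C; other temperatures follow from the activation energies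

The concentration to watch is free Q, which together with D enters the rate of D + Q → D.Q. Z starts from nothing, rises over a lag of one over the sum of the transfer constant and the constant of Z → Q, and then stands where its gain and loss balance, so Q arrives at a steady rate. At 125 °C on Thursday's the constant of Z → Q is 0.315 s⁻¹, and Q arrives at 0.344 mM s⁻¹, against 0.205 mM s⁻¹ on Friday's. Every Q delivered stands as free Q, as D.Q with its E, or as L.D.Q. Dividing the Q delivered after the lag by the L charged gives 30.9 % on Thursday's and 17.0 % on Friday's: this is the delivery number, the share of the charge that Q has reached by the end.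

One number is not enough, since part of that Q stands free. Taking D as what has left L, D captures Q in a pseudo-first-order way, and I reckon the free pool at the end as the supply over that capture constant: 0.750 mM on Thursday's, 1.86 mM on Friday's. By this reckoning a Q lives 2.18 s on Thursday's and 9.07 s on Friday's, shorter than the run. On Friday's this pool is about half of the delivery number. Subtracting it, I expect D.Q at 27.2 % on Thursday's and 7.66 % on Friday's. Thursday's amount lies under the solubility of 7.0 mM, so E does not enter. With L taken at its charge, and D.Q taken to have stood on average at half its end value, I reckon L.D.Q counted double at less than D.Q, 48.7 % of it on Thursday's and 19.6 % on Friday's. So the greater is D.Q on Thursday's and D.Q on Friday's.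

The forecast names D.Q and D.Q, with 24 % and 7.6 %, on the ground that “Q supply from the held J through Z limits D.Q formation”. Its Thursday's figure stands lower than mine.

The simulation gives D.Q on Thursday's, 23.8 % against 2.86 % of L.D.Q, and D.Q on Friday's, 7.12 % against 0.520 %. Thursday's flask repeated at 140 °C takes the same reckoning: Z → Q goes at 0.836 s⁻¹, Q arrives at 0.444 mM s⁻¹, and the delivery number is 42.3 %. A reckoned free pool of 0.383 mM leaves 40.3 %. That flask ends with 37.7 % of D.Q, its solid counted, and E, counted within that figure, stands at 1.47 % of the L charged.

The constants stand for no real mixture; the result is computed.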